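**Retrosynthetic overview**

1. Endgame: 2‑O‑tigloylation after desilylation; the 8,12‑lactone by iodolactonisation of the C12 ester onto a C8=C9 alkene; the C13 acetate and the free 4‑OH by reductive opening of a temporary C4–O–C13 lactone tether.
2. Key disconnection (C7–C11 made, temporary O–C9 bond broken): a copper‑carbenoid oxonium‑ylide [2,3] shift contracts the six‑membered oxacycle O–C5–C6–C7=C8–C9 of a 5,9‑epoxy‑bridged intermediate (8‑oxabicyclo[3.2.1]oct‑2‑ene) to the oxolane O–C5–C6–C7–C11.
3. Enabling feature: the ether oxygen on C5 is flanked by the tertiary C4 hydroxyl (anchor for a malonate tether). Its other carbon C11 is α to the C12 carbonyl (a carbenoid carbon) and bonded to C7. C7 is allylically related through C8 to C9, so the oxygen can first be parked on C9, and the C8 lactone oxygen is later delivered to the transposed C8=C9 alkene.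
4. Ring order: cyclopentane (silyloxycyclopentenone) → tetrahydrofuran lactol O–C9 → seven‑membered carbocycle (vinylsilane–oxocarbenium closure) → oxolane plus tether lactone (key step) → γ‑lactone.

Key step: step 12

Remark: target (guaiane) numbering is used for all intermediates: C1–C5 cyclopentane, C6–C10 complete the seven‑membered ring, C11 quaternary, C12 lactone C=O, C13 CH2OAc. α is the face of H‑1, H‑7, H‑8 and the C2 and C4 oxygens; β is the face of the C5–O, C7–C11 and C8–O bonds.
Assumption: (E)‑1‑nitroprop‑1‑ene is taken as a purchasable reagent (otherwise one dehydration from 1‑nitropropan‑2‑ol).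

**Route**

Step 1
Reactants: 1 (S)-4-(tert-butyldimethylsilyloxy)cyclopent-2-en-1-one
Product: 2 (1R,4S)-4-(tert-butyldimethylsilyloxy)-1-methylcyclopent-2-en-1-ol
Conditions: MeLi, Et2O, −78 °C; then H2O
Reagents that add atoms: methyllithium, [Li]C
Why: Organolithium 1,2-addition to the enone carbonyl should occur anti to the C2 silyloxy group and so set C4 with the methyl β and the hydroxyl α (cis to OTBS).

Step 2
Reactants: 2 (1R,4S)-4-(tert-butyldimethylsilyloxy)-1-methylcyclopent-2-en-1-ol
Product: 3 epoxy alcohol (1,5α-oxirane cis to 4α-OH and 2α-OTBS)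
Conditions: VO(acac)2 (cat.), t-BuOOH, CH2Cl2, 0 °C
Reagents that add atoms: tert-butyl hydroperoxide, CC(C)(C)OO
Why: Vanadium-catalysed hydroxyl-directed epoxidation of the tertiary allylic alcohol should deliver the oxirane to the α face syn to the hydroxyl, which places the future C5 oxygen.

Step 3
Reactants: 3 epoxy alcohol
Product: 4 cis-diol (4α-OH tertiary; 5α-OH secondary; C1 now CH2)
Conditions: LiAlH4, THF, 0 °C
Reagents that add atoms: none
Why: SN2 hydride opening of the epoxide should take place at C1, the carbon that is not neopentylic (C5 is flanked by quaternary C4), leaving the secondary C5 hydroxyl.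

Step 4
Reactants: 4 cis-diol
Product: 5 (2R,4S)-4-(tert-butyldimethylsilyloxy)-2-hydroxy-2-methylcyclopentan-1-one
Conditions: Dess–Martin periodinane, CH2Cl2, 0 °C → rt
Reagents that add atoms: none
Why: Dess–Martin oxidation converts only the secondary carbinol, and its neutral medium should avoid β-elimination of the C2 silyloxy group from the new C5 ketone.

Step 5
Reactants: 5 (2R,4S)-4-(tert-butyldimethylsilyloxy)-2-hydroxy-2-methylcyclopentan-1-one; 6 (E)-1-nitroprop-1-ene
Product: 7 nitro ketone (1β-[(S)-1-nitropropan-2-yl] trans to OTBS; sets C1 and C10)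
Conditions: (S)-proline (20 mol %), DMSO, rt
Reagents that add atoms: none
Why: Enamine-catalysed Michael addition of the ketone (enolisable only at C1, since C4 is quaternary) should place the side chain trans to OTBS at C1 and set C10 through the synclinal enamine–nitroalkene transition state that gives syn adducts, the (S)-proline sense being matched with the substrate bias.

Step 6
Reactants: 7 nitro ketone; 8 3-bromo-1-(trimethylsilyl)prop-1-yne
Product: 9 homopropargylic diol (5β-OH; 5α-CH2C≡C–SiMe3 = C6–C8)
Conditions: In powder, THF/H2O (1:1), rt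
Reagents that add atoms: none
Why: Indium-mediated Barbier propargylation of the chelating α-hydroxy ketone tolerates the free hydroxyl and the acidic nitroalkane, and attack from the α face opposite the C1 side chain and the C4 methyl should give the 5β-hydroxyl.

Step 7
Reactants: 9 homopropargylic diol
Product: 10 (Z)-vinylsilane diol
Conditions: H2 (1 atm), Lindlar catalyst, quinoline, EtOAc, rt
Reagents that add atoms: none
Why: Lindlar semihydrogenation adds hydrogen syn to the silylalkyne and should give the (Z)-vinylsilane without reducing the aliphatic nitro group.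

Step 8
Reactants: 10 (Z)-vinylsilane diol
Product: 12 lactol (5β,9-epoxy-9-hydroxy), via hydroxy aldehyde 11 (not isolated)
Conditions: NaOMe, MeOH, 0 °C; then aq. TiCl3, NH4OAc (pH 5), rt
Reagents that add atoms: water, O
Why: The Nef reaction (titanium(III) variant on the nitronate) unmasks C9 as the aldehyde, which the 5β-hydroxyl should trap at once as the five-membered lactol, forming the temporary O–C9 bond and shielding C10 from epimerisation.

Step 9
Reactants: 12 lactol
Product: 14 5β,9β-epoxyguai-7-en-4α-ol 2-O-TBS ether (8-oxabicyclo[3.2.1]oct-2-ene core), via oxocarbenium ion 13 (not isolated)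
Conditions: BF3·OEt2, CH2Cl2, −78 → −20 °C
Reagents that add atoms: none
Why: Vinylsilane-terminated cyclisation onto the cyclic oxocarbenium ion (silyl-Prins type) should close the seven-membered carbocycle by ipso attack of C8 on C9 with loss of silicon from the β-silyl cation, leaving the alkene at C7=C8; cis bridging of O between C5 and C9 is the only geometry open to the bicycle.

Step 10
Reactants: 14 5β,9β-epoxyguai-7-en-4α-ol 2-O-TBS ether; 15 tert-butyl hydrogen malonate
Product: 16 4-O-(tert-butyl malonyl) ester
Conditions: DCC, DMAP (cat.), CH2Cl2, 0 °C → rt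
Reagents that add atoms: none
Why: Steglich esterification is the standard acylation of tertiary alcohols and malonic half-esters are activated especially readily, so the tether that carries C11–C13 should be installed on the 4α-hydroxyl.

Step 11
Reactants: 16 4-O-(tert-butyl malonyl) ester
Product: 17 4-O-(tert-butyl diazomalonyl) ester
Conditions: 4-acetamidobenzenesulfonyl azide, DBU, MeCN, 0 °C → rt
Reagents that add atoms: 4-acetamidobenzenesulfonyl azide, CC(=O)Nc1ccc(cc1)S(=O)(=O)N=[N+]=[N-]
Why: Regitz diazo transfer to the activated malonate methylene should give the diazomalonate.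

Step 12
Reactants: 17 4-O-(tert-butyl diazomalonyl) ester
Product: 19 bridged tether lactone (5β,11-epoxy oxolane; C13→O4 δ-lactone; C12 tert-butyl ester; C8=C9), via oxonium ylide 18 (not isolated)
Conditions: Cu(hfacac)2 (5 mol %), CH2Cl2, reflux, slow addition
Reagents that add atoms: none
Why: The copper carbenoid from the diazomalonate is attacked by the lone pair of the bridging oxygen that points over the three-carbon bridge (six-membered ring through the C4 ester tether) to give oxonium ylide 18, which undergoes a suprafacial [2,3]-sigmatropic shift across O–C9–C8=C7: the C11–C7 bond forms, the temporary O–C9 bond breaks and the alkene moves to C8=C9. The closest known reaction type is the Cu- or Rh-catalysed intramolecular oxonium ylide formation/[2,3] rearrangement of allylic ethers, ring-contracting when the allylic C–O bond is endocyclic. The oxolane (O, C5, C6, C7, C11) arises by contraction of the six-membered oxacycle (O, C5, C6, C7, C8, C9) of 17 through a five-membered envelope transition state, and the δ-lactone is the six-membered ylide ring carried over unchanged. C7 is set because C11 can only be delivered from the oxygen-bridge (β) face of the rigid bicycle, and C11 is set by the tether, which forces the lactone carbonyl (C13) cis to C4 and hence the tert-butyl ester (C12) cis to C8. The step needs ylide formation to beat C–H insertion and cyclopropanation, which the proximal ether oxygen and the electrophilic copper catalyst should secure, and [2,3] to beat [1,2] shift, which the single allylic terminus held directly under C11 should secure.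

Step 13
Reactants: 19 bridged tether lactone
Product: 20 diol (4α-OH; 13-OH; C12 tert-butyl ester)
Conditions: LiBH4, THF, 0 °C
Reagents that add atoms: none
Why: Lithium borohydride reduces lactones but not tert-butyl esters, so the tether should be opened reductively to the C13 primary alcohol while the 4α-hydroxyl is set free and the C12 ester is kept.

Step 14
Reactants: 20 diol
Product: 21 13-acetate
Conditions: Ac2O, pyridine, DMAP (cat.), CH2Cl2, 0 °C
Reagents that add atoms: acetic anhydride, CC(=O)OC(C)=O
Why: Acetylation should take only the primary C13 hydroxyl, since the tertiary C4 hydroxyl does not react under these conditions.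

Step 15
Reactants: 21 13-acetate
Product: 22 9α-iodo-8β,12-olide
Conditions: I2, NaHCO3, MeCN, 0 °C
Reagents that add atoms: iodine, II
Why: Iodolactonisation in which the tert-butyl ester carbonyl attacks the iodonium ion and loses isobutene should close the γ-lactone 5-exo at C8 by anti addition, which puts the C8–O bond β (cis to C11) and iodine on C9.

Step 16
Reactants: 22 9α-iodo-8β,12-olide
Product: 23 2-O-TBS lactone acetate
Conditions: Bu3SnH, AIBN (cat.), toluene, 80 °C
Reagents that add atoms: none
Why: Radical deiodination with tributyltin hydride should remove the C9 iodine without touching lactone, acetate or silyl ether.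

Step 17
Reactants: 23 2-O-TBS lactone acetate
Product: 24 2α-alcohol
Conditions: HF·pyridine, THF, 0 °C → rt
Reagents that add atoms: none
Why: Fluoride cleavage of the secondary TBS ether under mildly acidic conditions should leave the acetate and the lactone intact.

Step 18
Reactants: 24 2α-alcohol; 25 tigloyl chloride
Product: 26 target CNP0112086.1
Conditions: pyridine, DMAP (cat.), CH2Cl2, 0 °C → rt
Reagents that add atoms: none
Why: DMAP-catalysed acylation should esterify the secondary 2α-hydroxyl with the (E)-acid chloride while the tertiary C4 hydroxyl stays free, the (E)-tiglate being the stable alkene geometry.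

**Compound list**

1 | (S)-4-(tert-butyldimethylsilyloxy)cyclopent-2-en-1-one | CC(C)(C)[Si](C)(C)O[C@H]1CC(=O)C=C1 | starting material
2 | (1R,4S)-4-(tert-butyldimethylsilyloxy)-1-methylcyclopent-2-en-1-ol | CC(C)(C)[Si](C)(C)O[C@H]1C[C@@](C)(O)C=C1 | intermediate
3 | epoxy alcohol (1,5α-oxirane cis to 4α-OH and 2α-OTBS) | CC(C)(C)[Si](C)(C)O[C@H]1C[C@@](C)(O)[C@H]2O[C@@H]12 | intermediate
4 | cis-diol (4α-OH, 5α-OH, 2α-OTBS) | CC(C)(C)[Si](C)(C)O[C@H]1C[C@@](C)(O)[C@@H](O)C1 | intermediate
5 | (2R,4S)-4-(tert-butyldimethylsilyloxy)-2-hydroxy-2-methylcyclopentan-1-one | CC(C)(C)[Si](C)(C)O[C@H]1C[C@@](C)(O)C(=O)C1 | intermediate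
6 | (E)-1-nitroprop-1-ene | C/C=C/[N+](=O)[O-] | starting material
7 | nitro ketone (1β-[(S)-1-nitropropan-2-yl], trans to OTBS) | CC(C)(C)[Si](C)(C)O[C@H]1C[C@@](C)(O)C(=O)[C@@H]1[C@H](C)C[N+](=O)[O-] | intermediate
8 | 3-bromo-1-(trimethylsilyl)prop-1-yne | C[Si](C)(C)C#CCBr | starting material
9 | homopropargylic diol (5β-OH, 5α-silylpropargyl) | CC(C)(C)[Si](C)(C)O[C@H]1C[C@@](C)(O)[C@@](O)(CC#C[Si](C)(C)C)[C@@H]1[C@H](C)C[N+](=O)[O-] | intermediate
10 | (Z)-vinylsilane diol | CC(C)(C)[Si](C)(C)O[C@H]1C[C@@](C)(O)[C@@](O)(C/C=C\[Si](C)(C)C)[C@@H]1[C@H](C)C[N+](=O)[O-] | intermediate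
11 | hydroxy aldehyde (C9 aldehyde) | CC(C)(C)[Si](C)(C)O[C@H]1C[C@@](C)(O)[C@@](O)(C/C=C\[Si](C)(C)C)[C@@H]1[C@H](C)C=O | intermediate (not isolated)
12 | lactol (5β,9-epoxy-9-hydroxy, both anomers) | CC(C)(C)[Si](C)(C)O[C@H]1C[C@@](C)(O)[C@]2(C/C=C\[Si](C)(C)C)OC(O)[C@@H](C)[C@H]12 | intermediate
13 | oxocarbenium ion (O=C9) | CC(C)(C)[Si](C)(C)O[C@H]1C[C@@](C)(O)[C@]2(C/C=C\[Si](C)(C)C)[O+]=C[C@@H](C)[C@H]12 | intermediate (not isolated)
14 | 5β,9β-epoxyguai-7-en-4α-ol 2-O-TBS ether | CC(C)(C)[Si](C)(C)O[C@H]1C[C@@](C)(O)[C@@]23CC=C[C@H](O3)[C@@H](C)[C@H]12 | intermediate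
15 | tert-butyl hydrogen malonate | CC(C)(C)OC(=O)CC(O)=O | starting material
16 | 4-O-(tert-butyl malonyl) ester of 14 | CC(C)(C)[Si](C)(C)O[C@H]1C[C@@](C)(OC(=O)CC(=O)OC(C)(C)C)[C@@]23CC=C[C@H](O3)[C@@H](C)[C@H]12 | intermediate
17 | 4-O-(tert-butyl diazomalonyl) ester | CC(C)(C)[Si](C)(C)O[C@H]1C[C@@](C)(OC(=O)C(=[N+]=[N-])C(=O)OC(C)(C)C)[C@@]23CC=C[C@H](O3)[C@@H](C)[C@H]12 | intermediate
18 | oxonium ylide | CC(C)(C)[Si](C)(C)O[C@H]1C[C@@]2(C)OC(=O)[C-](C(=O)OC(C)(C)C)[O+]3[C@@]24CC=C[C@H]3[C@@H](C)[C@H]14 | intermediate (not isolated)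
19 | bridged tether lactone (5β,11-epoxy; C13→O4 δ-lactone; C12 tert-butyl ester; Δ8) | CC(C)(C)[Si](C)(C)O[C@H]1C[C@@]2(C)OC(=O)[C@]3(C(=O)OC(C)(C)C)O[C@@]24C[C@H]3C=C[C@@H](C)[C@H]14 | intermediate
20 | diol (4α-OH, 13-OH, C12 tert-butyl ester) | CC(C)(C)[Si](C)(C)O[C@H]1C[C@@](C)(O)[C@@]23C[C@@H](C=C[C@@H](C)[C@H]12)[C@@](CO)(C(=O)OC(C)(C)C)O3 | intermediate
21 | 13-acetate | CC(C)(C)[Si](C)(C)O[C@H]1C[C@@](C)(O)[C@@]23C[C@@H](C=C[C@@H](C)[C@H]12)[C@@](COC(C)=O)(C(=O)OC(C)(C)C)O3 | intermediate
22 | 9α-iodo-8β,12-olide | CC(C)(C)[Si](C)(C)O[C@H]1C[C@@](C)(O)[C@@]23C[C@H]4[C@@H]([C@@H](I)[C@@H](C)[C@H]12)OC(=O)[C@@]4(COC(C)=O)O3 | intermediate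
23 | 2-O-TBS lactone acetate | CC(C)(C)[Si](C)(C)O[C@H]1C[C@@](C)(O)[C@@]23C[C@H]4[C@@H](C[C@@H](C)[C@H]12)OC(=O)[C@@]4(COC(C)=O)O3 | intermediate
24 | 2α-alcohol | O[C@H]1C[C@@](C)(O)[C@@]23C[C@H]4[C@@H](C[C@@H](C)[C@H]12)OC(=O)[C@@]4(COC(C)=O)O3 | intermediate
25 | tigloyl chloride, (E)-2-methylbut-2-enoyl chloride | C/C=C(\C)C(Cl)=O | starting material
26 | CNP0112086.1 | C/C=C(\C)C(=O)O[C@H]1C[C@@](C)(O)[C@@]23C[C@H]4[C@@H](C[C@@H](C)[C@H]12)OC(=O)[C@@]4(COC(C)=O)O3 | target

**Step count and risks**

Total step count: 18. Longest linear sequence: 18 steps (from 1; compounds 6, 8, 15 and 25 are purchased).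

Steps most likely to fail:

Step 12. The carbenoid may be diverted into C–H insertion (allylic C6–H or C3–H) or cyclopropanation of C7=C8, or the ylide may collapse by [1,2] shift instead of [2,3]. The fallback avoids the carbenoid and sets out from malonate 16. A Pd(0)-catalysed ring-opening allylic alkylation (Pd(PPh3)4, NaH, THF) would ionise the allylic C9–O bond of the bridge anti to palladium, and the tethered malonate carbanion would attack C7 from the β face, giving the ring-opened hydroxy malonate F1. Oxidative C–O closure (I2, K2CO3, MeCN: α-iodination of the malonate, then 5-exo displacement by the 5β-alkoxide) would then give 19, where the route is rejoined.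

Step 10. The hindered tertiary 4α-hydroxyl may not be acylated, with the activated half-ester lost as N-acylurea. The fallback sets out from 14 and uses a thermally generated acyl ketene instead. Heating 14 with Meldrum's acid (toluene, 90 °C) should give the malonic half-ester F2, whose free acid is tert-butylated under neutral conditions (N,N'-diisopropyl-O-tert-butylisourea, CH2Cl2, rt) to come back at 16.

Step 9. The vinylsilane may be protodesilylated, or the lactol may oligomerise instead of closing the strained bridged ring. The fallback reverses the polarity of the C8–C9 bond formation and sets out from lactol 12. Iododesilylation with retention (NIS, MeCN, 0 °C) would give the (Z)-vinyl iodide lactol F3. Intramolecular Nozaki–Hiyama–Kishi addition to its open hydroxy-aldehyde form (CrCl2, cat. NiCl2, DMSO) would give the cycloheptenetriol F4. Acid-catalysed allylic etherification by the 5β-hydroxyl (PPTS, CH2Cl2) would then close the O–C9 bridge and come back at 14.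

**Further compounds**

F1 | step 12 | ring-opened hydroxy malonate (C7–C11 bond, seven-membered C13→O4 lactone, 5β-OH, Δ8) | CC(C)(C)[Si](C)(C)O[C@H]1C[C@@]2(C)OC(=O)C(C(=O)OC(C)(C)C)[C@@H]3C=C[C@@H](C)[C@H]1[C@]2(O)C3
F2 | step 10 | malonic half-ester (4-O-carboxyacetyl ester of 14) | CC(C)(C)[Si](C)(C)O[C@H]1C[C@@](C)(OC(=O)CC(O)=O)[C@@]23CC=C[C@H](O3)[C@@H](C)[C@H]12
F3 | step 9 | (Z)-vinyl iodide lactol | CC(C)(C)[Si](C)(C)O[C@H]1C[C@@](C)(O)[C@]2(C/C=C\I)OC(O)[C@@H](C)[C@H]12
F4 | step 9 | cyclohept-7-ene-4α,5β,9-triol 2-O-TBS ether | CC(C)(C)[Si](C)(C)O[C@H]1C[C@@](C)(O)[C@@]2(O)CC=CC(O)[C@@H](C)[C@H]12
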